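- 6 questions on 3 flasks stand below, and I answer them with one division: how the reagent charge splits, at the stop, between target and the rest.

the same everywhere: starting material 44 mM; free catalyst 26 µM
- autumn: reagent 28 mM; run made earlier
- dawn: reagent 130 mM; run made earlier
- grey: reagent 22.0 mM; time 4.0 d
- ochre: reagent 44.0 mM; time 4.0 d
- blue: reagent 88.0 mM; time 4.0 d

| run | time / d | starting material / % | target / % | catalyst intermediate A / % | catalyst intermediate C / % |
|---|---|---|---|---|---|
| autumn | 0.500 | 78.3 | 19.8 | 0.1 | 1.7 |
| autumn | 1.25 | 62.0 | 37.1 | 1.3 | 0 |
| autumn | 2.50 | 53.9 | 45.0 | 0 | 0.1 |
| autumn | 4.00 | 55.7 | 46.5 | 0 | 1.2 |
| dawn | 1.04 | 51.4 | 48.4 | 0 | 1.3 |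
| dawn | 2.08 | 27.1 | 71.7 | 0 | 0 |
| dawn | 3.00 | 22.0 | 78.7 | 1.3 | 0 |
| dawn | 4.00 | 18.8 | 79.7 | 0 | 0 |

(scatter of a reading: 1 percentage point)

- a species is counted by the starting material in it: one spent catalyst counts as two
- the analysis behind the earlier runs scatters by 1 percentage point, standard deviation
- steps thought possible: starting material + free catalyst -> catalyst intermediate A; reagent + catalyst intermediate A -> catalyst intermediate B; catalyst intermediate B -> by-product + catalyst intermediate C; catalyst intermediate C -> free catalyst + target; 2 catalyst intermediate A -> spent catalyst; 2 reagent -> homo dimer

- which of these there is most of at the end, counted by the starting material in it, grey (starting material / catalyst intermediate A / target / catalyst intermediate C)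
- which of these there is most of at the end, counted by the starting material in it, ochre (starting material / catalyst intermediate A / target / catalyst intermediate C)
- which of these there is most of at the end, counted by the starting material in it, blue (starting material / catalyst intermediate A / target / catalyst intermediate C)
- how much there is at the end of the one of these that leads, in percent of the starting material charged: grey
- how much there is at the end of the one of these that leads, in percent of the starting material charged: ochre
- how much there is at the end of the one of these that leads, in percent of the starting material charged: blue

- The catalyst charge is 0.0591 % of the starting material charge, so I let starting material and target share that charge between them.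
- Autumn stops with 55.7 % of the starting material unreacted and dawn with 18.8 %, so I look at the reagent instead. By the steps thought possible, each target made takes one reagent, so as a fraction of the reagent charge the target reads 73.1 % in autumn and 27.0 % in dawn.
- My two amounts are the reagent spent on target and the reagent not spent on it. Their quotient is the waste ratio 0.369, here for autumn, and 2.71 for dawn.
- The ratio can climb with the charge, since the possible loss of two reagent to homo dimer goes with the square of reagent.
- In common logarithms the ratio rises 0.866 while the reagent charge rises 0.667, which reads as a power of 1.30. I use this as a straight line, with starting material held at 44 mM.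
- My reckoning takes target as the reagent-to-starting-material charge fraction divided by one plus the ratio. Grey has ratio 0.269, so target is 39.4 % and starting material leads at 60.6 %. Ochre has 0.663, so target leads at 60.1 %. Blue has 1.63, so target leads at 76.0 %.
- The forecast names starting material for grey at 60 %, target for ochre at 56 % and target for blue at 71 %, on the ground “Reagent is therefore being wasted, or the catalyst dies”. For ochre and blue it stands lower than my reckoning.
- The flasks give starting material at 60.7 % in grey, target at 59.2 % in ochre and target at 74.7 % in blue.

    starting material + free catalyst → catalyst intermediate A (k = 3800 M⁻¹ h⁻¹)
    reagent + catalyst intermediate A → catalyst intermediate B (k = 6700 M⁻¹ h⁻¹)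
    catalyst intermediate B → by-product + catalyst intermediate C (k = 140 h⁻¹)
    catalyst intermediate C → free catalyst + target (k = 91.0 h⁻¹)
    2 catalyst intermediate A → spent catalyst (k = 3000 M⁻¹ h⁻¹)
    2 reagent → homo dimer (k = 0.590 M⁻¹ h⁻¹)

- Grey ends with 1.4 % of its reagent left against 61 % of its starting material, which makes reagent the limiting reagent. At 0.516 d the step to catalyst intermediate B uses reagent at 4.8 times the rate of the loss to homo dimer, and grey's waste ratio from its result is 0.273. The neighbour like grey but with 26 mM of starting material has grey's reagent charge, so carrying the ratio over gives target at 66.7 % of its starting material, and that flask ends at 64.9 %.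

The numbers in the tables were computed with constants of no real substance; noise was put on by code.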